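**Plan**
- Half 1 (locants 2–8a and 1'–6') is the flavone whose 4'-oxygen forms the bridge, and half 2 (locants 2''–8a'' and 1'''–6''') carries that oxygen at C6''. There is no stereocentre, so no stereocontrol is needed.
- Enabling feature: in ring A of half 1 the neighbouring carbons C8a and C4a carry O1 and the acyl carbon C4, and C5 beside C4a carries oxygen. This 1-oxy-2-acyl-3-alkoxy array is what a 3-alkoxybenzyne gives when the O and C of a carboxyl group are delivered across its triple bond.
- Cuts, in order: the two chelated 5-O-methyl groups and a 4'''-O-benzyl group are added as masks. Then C8a–O1, C4a–C4 and O1–C2 of the half 1 pyranone are cut, giving a silylaryl triflate and an arylpropiolic acid that holds all of half 2. Next comes C1'–C2 (aryl iodide plus propiolic acid), then O1''–C2'' and C2''–C3'' (chalcone), then the ether O–C4' (SNAr), and last C4a''–C4'' (acylation).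
- Forward: ring A of half 2 comes from syringaldehyde, followed by the diaryl ether to ring B of half 1, the chalcone, and ring C of half 2. The sequence nitro → amine → iodide → propiolic acid follows. The aryne step then brings in ring A and closes ring C of half 1, and one Lewis acid step frees three phenols.

Key step: step 11

Remark: the only stereogenic element on the way is the E double bond of chalcone 8, which disappears on aromatisation in step 5. All compounds marked as starting materials are taken to be commercial.

**Step 1**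
Reactants: 1 syringaldehyde (4-hydroxy-3,5-dimethoxybenzaldehyde)
Product: 3 2,6-dimethoxybenzene-1,4-diol, via aryl formate 2 (not isolated)
Conditions: H2O2 (30 % aq, 1.05 equiv), NaOH (1 M aq), THF, N2, 0 °C → rt; then HCl
Reagents that add atoms: hydrogen peroxide, OO
Why: Dakin oxidation, in which hydroperoxide adds to the aldehyde of a para-hydroxybenzaldehyde, the electron-rich aryl group migrates to oxygen and formate 2 is saponified in the same alkaline medium, while exclusion of air and a near-stoichiometric charge of oxidant should keep the hydroquinone from going on to the quinone.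

**Step 2**
Reactants: 3 2,6-dimethoxybenzene-1,4-diol
Product: 4 1-(3,6-dihydroxy-2,4-dimethoxyphenyl)ethan-1-one
Conditions: AcOH, BF3·OEt2, 85 °C, Ar; then ice–water
Reagents that add atoms: acetic acid, CC(=O)O
Why: Friedel–Crafts acylation with the AcOH–BF3 couple, in which the two free ring carbons of 3 are symmetry-related and lie ortho to the unhindered hydroxyl, so a single ketone should form, and chelation of its carbonyl group to that hydroxyl deactivates the ring towards a second acylation.

**Step 3**
Reactants: 4 1-(3,6-dihydroxy-2,4-dimethoxyphenyl)ethan-1-one; 5 1-fluoro-4-nitrobenzene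
Product: 6 1-[6-hydroxy-2,4-dimethoxy-3-(4-nitrophenoxy)phenyl]ethan-1-one
Conditions: 5 (1.0 equiv), K2CO3 (1.1 equiv), DMF, 70 °C, Ar
Reagents that add atoms: none
Why: Nucleophilic aromatic substitution (SNAr), in which the non-chelated C3 phenoxide attacks the para-nitro-activated fluoride while the C6 hydroxyl stays hydrogen-bonded to the acetyl group, the same bias that governs selective O-alkylation of 2,5-dihydroxyacetophenones.

**Step 4**
Reactants: 6 1-[6-hydroxy-2,4-dimethoxy-3-(4-nitrophenoxy)phenyl]ethan-1-one; 7 4-(benzyloxy)benzaldehyde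
Product: 8 (E)-3-[4-(benzyloxy)phenyl]-1-[6-hydroxy-2,4-dimethoxy-3-(4-nitrophenoxy)phenyl]prop-2-en-1-one
Conditions: KOH (50 % aq), EtOH, rt; then 1 M HCl
Reagents that add atoms: none
Why: Claisen–Schmidt condensation, in which the methyl ketone enolate adds to the non-enolisable aldehyde and E1cB loss of water gives the conjugated enone with the thermodynamically preferred E geometry, the nitrophenyl ether being displaced far too slowly at room temperature to interfere.

**Step 5**
Reactants: 8 (E)-3-[4-(benzyloxy)phenyl]-1-[6-hydroxy-2,4-dimethoxy-3-(4-nitrophenoxy)phenyl]prop-2-en-1-one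
Product: 9 2-[4-(benzyloxy)phenyl]-5,7-dimethoxy-6-(4-nitrophenoxy)-4H-chromen-4-one
Conditions: I2 (10 mol %), DMSO, 130 °C
Reagents that add atoms: none
Why: Iodine-catalysed oxidative cyclisation of a 2'-hydroxychalcone in DMSO, the standard flavone synthesis, which forms O1''–C2'' and leaves the C2''=C3'' double bond, with DMSO as terminal oxidant that regenerates iodine and with the nitro group, the benzyl ether and the methyl ethers inert.

**Step 6**
Reactants: 9 2-[4-(benzyloxy)phenyl]-5,7-dimethoxy-6-(4-nitrophenoxy)-4H-chromen-4-one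
Product: 10 6-(4-aminophenoxy)-2-[4-(benzyloxy)phenyl]-5,7-dimethoxy-4H-chromen-4-one
Conditions: Fe powder, NH4Cl, EtOH/THF/H2O, 75 °C
Reagents that add atoms: none
Why: Béchamp-type reduction with zerovalent iron under nearly neutral conditions, which takes the nitro group to the amine by electron transfer and protonation and spares the benzyl ether and the chromenone double bond that catalytic hydrogenation would endanger.

**Step 7**
Reactants: 10 6-(4-aminophenoxy)-2-[4-(benzyloxy)phenyl]-5,7-dimethoxy-4H-chromen-4-one
Product: 12 2-[4-(benzyloxy)phenyl]-6-(4-iodophenoxy)-5,7-dimethoxy-4H-chromen-4-one, via diazonium tosylate 11 (not isolated)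
Conditions: p-TsOH·H2O (3 equiv), NaNO2 (2 equiv), KI (2.5 equiv), MeCN/H2O, 10 °C → rt
Reagents that add atoms: potassium iodide, [K+].[I-]; for intermediate 11 only: sodium nitrite, [Na+].[O-]N=O, and p-toluenesulfonic acid, Cc1ccc(S(=O)(=O)O)cc1
Why: Sandmeyer-type iododediazoniation, in which the stable arenediazonium tosylate 11 is reduced by iodide to the aryl radical that picks up iodine without copper, and no ring of the molecule is nucleophilic enough for azo coupling because no free phenol is present.

**Step 8**
Reactants: 12 2-[4-(benzyloxy)phenyl]-6-(4-iodophenoxy)-5,7-dimethoxy-4H-chromen-4-one; 13 propiolic acid (prop-2-ynoic acid)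
Product: 14 3-[4-({2-[4-(benzyloxy)phenyl]-5,7-dimethoxy-4-oxo-4H-chromen-6-yl}oxy)phenyl]prop-2-ynoic acid
Conditions: 13 (1.2 equiv), Pd(PPh3)4 (5 mol %), DBU (2.5 equiv), DMSO, 30 °C; then 1 M HCl
Reagents that add atoms: none
Why: Copper-free Sonogashira coupling of an aryl iodide with propiolic acid, in which oxidative addition to zerovalent palladium is easy near room temperature and DBU supplies the alkynyl carboxylate, while the low temperature and the absence of copper hold back decarboxylation and alkyne dimerisation.

**Step 9**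
Reactants: 15 3,5-dimethoxyphenol
Product: 16 2-bromo-3,5-dimethoxyphenol
Conditions: NBS (1.0 equiv), CH2Cl2, −78 °C → 0 °C
Reagents that add atoms: N-bromosuccinimide, O=C1CCC(=O)N1Br
Why: Electrophilic aromatic bromination, in which NBS in a non-polar solvent is guided by hydrogen bonding to the phenol towards the ortho carbon C2, which is also para to the C5 methoxy group, while C4 is shielded between two methoxy groups.

**Step 10**
Reactants: 16 2-bromo-3,5-dimethoxyphenol
Product: 19 3,5-dimethoxy-2-(trimethylsilyl)phenyl trifluoromethanesulfonate, via silyl ether 17 (not isolated), via lithium phenoxide 18 (not isolated)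
Conditions: HMDS, THF, 70 °C, then evaporation; n-BuLi, THF, −78 °C; Tf2O, −78 °C → rt
Reagents that add atoms: hexamethyldisilazane, C[Si](C)(C)N[Si](C)(C)C; trifluoromethanesulfonic anhydride, O=S(=O)(OS(=O)(=O)C(F)(F)F)C(F)(F)F; for intermediate 18 only: n-butyllithium, [Li]CCCC
Why: O-silylation, bromine–lithium exchange and retro-Brook (1,3 O-to-C) silyl migration give phenoxide 18, which is triflated in the same flask, the standard way from an ortho-bromophenol to an ortho-silylaryl triflate.

**Step 11**
Reactants: 14 3-[4-({2-[4-(benzyloxy)phenyl]-5,7-dimethoxy-4-oxo-4H-chromen-6-yl}oxy)phenyl]prop-2-ynoic acid; 19 3,5-dimethoxy-2-(trimethylsilyl)phenyl trifluoromethanesulfonate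
Product: 22 2-[4-({2-[4-(benzyloxy)phenyl]-5,7-dimethoxy-4-oxo-4H-chromen-6-yl}oxy)phenyl]-5,7-dimethoxy-4H-chromen-4-one, via aryne 20 (not isolated), via hydroxyaryl ynone 21 (not isolated)
Conditions: 19 (2 equiv), CsF (5 equiv), THF (0.02 M in 14), 125 °C, sealed tube
Reagents that add atoms: none
Why: Fluoride removes the silyl group of 19 and triflate departs to give aryne 20, whereupon the caesium carboxylate of 14 bonds to the aryne carbon distal to the flanking methoxy group (the future C8a) and leaves the aryl anion on the carbon next to that group (the future C4a). This anion attacks its own carboxyl carbon (4-exo-trig) and the strained four-membered alkoxide opens to the phenoxide of ynone 21, so that the aryne has formally entered the C–O bond of the acid and C8a–O1 and C4a–C4 are made. The phenoxide then adds to the β-carbon of the ynone in a 6-endo-dig oxa-Michael closure that forms O1–C2 and, after protonation at C3, ring C of half 1. The closest known reaction type is the thermal insertion of arynes into carboxylic acids to give ortho-hydroxyaryl ketones, which with arylpropiolic acids runs on to flavones and is here only applied to a larger acid. No stereocentre arises; the required regiochemistry is secured by the inductive pull and ring distortion that the methoxy group beside the triple bond imposes, and high dilution at 125 °C should favour acyl transfer over proton capture by the aryl anion. The endo mode is secured by the polarisation of the ynone, by the aprotic medium in which a 5-exo vinyl anion is not trapped and can revert, and by the stability of the 4-pyranone, while 14 offers no OH or NH besides the acid itself to intercept 20.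

**Step 12**
Reactants: 22 2-[4-({2-[4-(benzyloxy)phenyl]-5,7-dimethoxy-4-oxo-4H-chromen-6-yl}oxy)phenyl]-5,7-dimethoxy-4H-chromen-4-one
Product: 23 5-hydroxy-2-(4-{[5-hydroxy-2-(4-hydroxyphenyl)-7-methoxy-4-oxo-4H-chromen-6-yl]oxy}phenyl)-7-methoxy-4H-chromen-4-one (the target)
Conditions: BCl3 (1 M in CH2Cl2, 8 equiv), C6HMe5 (4 equiv), CH2Cl2, −78 °C → rt; then 1 M HCl/THF
Reagents that add atoms: none
Why: Chelation-directed ether cleavage, in which BCl3 bridges each C4 carbonyl oxygen and the peri 5-methoxy oxygen so that chloride removes only these two methyl groups, the benzyl ether is ionised by the same reagent and its cation is caught by pentamethylbenzene, and the 7-methoxy groups and the diaryl ether have no such activation.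

**Compound list**
1 | syringaldehyde (4-hydroxy-3,5-dimethoxybenzaldehyde) | COc1cc(C=O)cc(OC)c1O | starting material
2 | 4-hydroxy-3,5-dimethoxyphenyl formate | COc1cc(OC=O)cc(OC)c1O | intermediate
3 | 2,6-dimethoxybenzene-1,4-diol | COc1cc(O)cc(OC)c1O | intermediate
4 | 1-(3,6-dihydroxy-2,4-dimethoxyphenyl)ethan-1-one | CC(=O)c1c(O)cc(OC)c(O)c1OC | intermediate
5 | 1-fluoro-4-nitrobenzene | O=[N+]([O-])c1ccc(F)cc1 | starting material
6 | 1-[6-hydroxy-2,4-dimethoxy-3-(4-nitrophenoxy)phenyl]ethan-1-one | CC(=O)c1c(O)cc(OC)c(Oc2ccc([N+](=O)[O-])cc2)c1OC | intermediate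
7 | 4-(benzyloxy)benzaldehyde | O=Cc1ccc(OCc2ccccc2)cc1 | starting material
8 | (E)-3-[4-(benzyloxy)phenyl]-1-[6-hydroxy-2,4-dimethoxy-3-(4-nitrophenoxy)phenyl]prop-2-en-1-one | COc1cc(O)c(C(=O)/C=C/c2ccc(OCc3ccccc3)cc2)c(OC)c1Oc1ccc([N+](=O)[O-])cc1 | intermediate
9 | 2-[4-(benzyloxy)phenyl]-5,7-dimethoxy-6-(4-nitrophenoxy)-4H-chromen-4-one | O=[N+]([O-])c1ccc(Oc2c(OC)cc3oc(-c4ccc(OCc5ccccc5)cc4)cc(=O)c3c2OC)cc1 | intermediate
10 | 6-(4-aminophenoxy)-2-[4-(benzyloxy)phenyl]-5,7-dimethoxy-4H-chromen-4-one | Nc1ccc(Oc2c(OC)cc3oc(-c4ccc(OCc5ccccc5)cc4)cc(=O)c3c2OC)cc1 | intermediate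
11 | 4-({2-[4-(benzyloxy)phenyl]-5,7-dimethoxy-4-oxo-4H-chromen-6-yl}oxy)benzenediazonium 4-methylbenzenesulfonate | N#[N+]c1ccc(Oc2c(OC)cc3oc(-c4ccc(OCc5ccccc5)cc4)cc(=O)c3c2OC)cc1.Cc1ccc(S(=O)(=O)[O-])cc1 | intermediate
12 | 2-[4-(benzyloxy)phenyl]-6-(4-iodophenoxy)-5,7-dimethoxy-4H-chromen-4-one | Ic1ccc(Oc2c(OC)cc3oc(-c4ccc(OCc5ccccc5)cc4)cc(=O)c3c2OC)cc1 | intermediate
13 | propiolic acid (prop-2-ynoic acid) | C#CC(=O)O | starting material
14 | 3-[4-({2-[4-(benzyloxy)phenyl]-5,7-dimethoxy-4-oxo-4H-chromen-6-yl}oxy)phenyl]prop-2-ynoic acid | OC(=O)C#Cc1ccc(Oc2c(OC)cc3oc(-c4ccc(OCc5ccccc5)cc4)cc(=O)c3c2OC)cc1 | intermediate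
15 | 3,5-dimethoxyphenol | COc1cc(O)cc(OC)c1 | starting material
16 | 2-bromo-3,5-dimethoxyphenol | COc1cc(O)c(Br)c(OC)c1 | intermediate
17 | (2-bromo-3,5-dimethoxyphenoxy)trimethylsilane | COc1cc(O[Si](C)(C)C)c(Br)c(OC)c1 | intermediate
18 | lithium 3,5-dimethoxy-2-(trimethylsilyl)phenoxide | COc1cc([O-])c([Si](C)(C)C)c(OC)c1.[Li+] | intermediate
19 | 3,5-dimethoxy-2-(trimethylsilyl)phenyl trifluoromethanesulfonate | COc1cc(OC)c([Si](C)(C)C)c(OS(=O)(=O)C(F)(F)F)c1 | intermediate
20 | 3,5-dimethoxybenzyne (1,2-didehydro-3,5-dimethoxybenzene) | COC1=CC(OC)=CC#C1 | intermediate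
21 | 2-[4-(benzyloxy)phenyl]-6-{4-[3-(2-hydroxy-4,6-dimethoxyphenyl)-3-oxoprop-1-yn-1-yl]phenoxy}-5,7-dimethoxy-4H-chromen-4-one | COc1cc(O)c(C(=O)C#Cc2ccc(Oc3c(OC)cc4oc(-c5ccc(OCc6ccccc6)cc5)cc(=O)c4c3OC)cc2)c(OC)c1 | intermediate
22 | 2-[4-({2-[4-(benzyloxy)phenyl]-5,7-dimethoxy-4-oxo-4H-chromen-6-yl}oxy)phenyl]-5,7-dimethoxy-4H-chromen-4-one | COc1cc(OC)c2c(=O)cc(-c3ccc(Oc4c(OC)cc5oc(-c6ccc(OCc7ccccc7)cc6)cc(=O)c5c4OC)cc3)oc2c1 | intermediate
23 | 5-hydroxy-2-(4-{[5-hydroxy-2-(4-hydroxyphenyl)-7-methoxy-4-oxo-4H-chromen-6-yl]oxy}phenyl)-7-methoxy-4H-chromen-4-one | COc1cc(O)c2c(=O)cc(-c3ccc(Oc4c(OC)cc5oc(-c6ccc(O)cc6)cc(=O)c5c4O)cc3)oc2c1 | target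

**Totals**
Total step count: 12.
Longest linear sequence: 10 steps (steps 1–8, 11 and 12, from syringaldehyde). The aryne precursor is a two-step side branch (steps 9 and 10).

**Steps most likely to fail**

**1. Step 11.** Several processes can compete with the insertion:
- The aryl anion may take up a proton before acyl transfer, which amounts to plain O-arylation of the acid.
- The aryl anion may add to the alkyne terminus instead of the carboxyl carbon.
- The caesium propiolate may lose CO2 at 125 °C.
- The phenoxide may close in the 5-exo mode.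

The fallback builds the same pyranone by palladium-catalysed carbonylative annulation. It sets out from iodide 12 and phenol 15 and comes back at 22. Sonogashira coupling of 12 with trimethylsilylacetylene (PdCl2(PPh3)2, CuI, Et3N, THF) should give the trimethylsilylalkyne F1. K2CO3 in MeOH should then give the terminal alkyne F2. In parallel, N-iodosuccinimide in CH2Cl2 should convert 15 into 2-iodo-3,5-dimethoxyphenol F3. Heating F2 and F3 under CO with PdCl2(dppf) in Et2NH (100 °C, pressure vessel) should pass through ynone 21, which the amine medium steers into 6-endo closure to 22.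

**2. Step 8.** Palladium and base may decarboxylate propiolic acid or the product. A terminal alkyne would then form, followed by a second arylation to a diarylalkyne.

The fallback changes the oxidation level of the three-carbon unit. It sets out from 12 and comes back at 14. Sonogashira coupling of 12 with propargyl alcohol (PdCl2(PPh3)2, CuI, Et3N, THF, rt) should give the propargylic alcohol F4. Oxidation with catalytic TEMPO and PhI(OAc)2 in MeCN/H2O should then take F4 to acid 14 without touching the benzyl ether or the chromenone.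

**3. Step 3.** Three things may go wrong: loss of chemoselectivity between the two hydroxyl groups, double arylation, or air oxidation of the hydroquinone under base.

The fallback forms the ether on a monophenol before the second oxygen exists. It sets out from 1 and 5 and comes back at 6.
- SNAr of 1 with 5 (K2CO3, DMF, 80 °C) should give 3,5-dimethoxy-4-(4-nitrophenoxy)benzaldehyde F5.
- Baeyer–Villiger oxidation with mCPBA in CH2Cl2 should give the aryl formate F6.
- Methanolysis (K2CO3, MeOH) should give 3,5-dimethoxy-4-(4-nitrophenoxy)phenol F7.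
- Friedel–Crafts acylation with AcOH/BF3·OEt2 at 85 °C, at either of the two equivalent positions ortho to the hydroxyl, should give 6.

**Further compounds**
F1 | step 11 | 2-[4-(benzyloxy)phenyl]-5,7-dimethoxy-6-{4-[(trimethylsilyl)ethynyl]phenoxy}-4H-chromen-4-one | C[Si](C)(C)C#Cc1ccc(Oc2c(OC)cc3oc(-c4ccc(OCc5ccccc5)cc4)cc(=O)c3c2OC)cc1
F2 | step 11 | 2-[4-(benzyloxy)phenyl]-6-(4-ethynylphenoxy)-5,7-dimethoxy-4H-chromen-4-one | C#Cc1ccc(Oc2c(OC)cc3oc(-c4ccc(OCc5ccccc5)cc4)cc(=O)c3c2OC)cc1
F3 | step 11 | 2-iodo-3,5-dimethoxyphenol | Ic1c(O)cc(OC)cc1OC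
F4 | step 8 | 2-[4-(benzyloxy)phenyl]-6-[4-(3-hydroxyprop-1-yn-1-yl)phenoxy]-5,7-dimethoxy-4H-chromen-4-one | OCC#Cc1ccc(Oc2c(OC)cc3oc(-c4ccc(OCc5ccccc5)cc4)cc(=O)c3c2OC)cc1
F5 | step 3 | 3,5-dimethoxy-4-(4-nitrophenoxy)benzaldehyde | COc1cc(C=O)cc(OC)c1Oc1ccc([N+](=O)[O-])cc1
F6 | step 3 | 3,5-dimethoxy-4-(4-nitrophenoxy)phenyl formate | COc1cc(OC=O)cc(OC)c1Oc1ccc([N+](=O)[O-])cc1
F7 | step 3 | 3,5-dimethoxy-4-(4-nitrophenoxy)phenol | COc1cc(O)cc(OC)c1Oc1ccc([N+](=O)[O-])cc1
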